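**Strategy.** The seven-membered dioxepinone is disconnected at the diaryl ether bond between the ring A oxygen on C2 and ring B carbon C6′. Ring B, the lactol-bearing ring, has C6′ para to the free phenol on C3′ and ortho to the ester oxygen on C1′, while C2′, the other carbon ortho to that oxygen, is blocked by the fumaroyloxymethyl arm. Two-electron oxidation of the C3′ phenol in an allyl-protected depside therefore lets the ring A hydroxyl add to C6′, closing the central ring and forming the ether bond in one operation. The precursor is the ring A 2-hydroxybenzoate of a ring B phenol whose future lactol is still an open aldehyde beside an allyl ester.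

Key step: step 11

Atom labels: ring A runs C1 (ester carbonyl attached), C2 (OH), C3 (CHO), C4 (O), C5 (H), C6 (CH3); ring B runs C1′ (ester oxygen), C2′ (CH2O arm), C3′ (phenol), C4′ (carboxyl), C5′ (formyl or lactol carbon), C6′ (ether carbon).

Remark: the lactol carbon equilibrates with the open formyl acid in solution, so its (R) configuration is assumed to be fixable only by crystallisation and is set last; the alkaloid whose less soluble salt holds (R), quinidine or quinine, is not assigned in advance.

**Route**

Step 1
Reactants: 1 methyl orsellinate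
Product: 3 methyl 3-formyl-2,4-dihydroxy-6-methylbenzoate, via α-chloro ether 2 (not isolated)
Conditions: Cl2CHOMe, TiCl4, CH2Cl2, −10 → 0 °C; then aq. HCl
Reagents that add atoms: dichloromethyl methyl ether (COC(Cl)Cl); water (O)
Why: Rieche formylation, in which titanium bound to the phenol oxygens delivers the electrophile to C3, the position ortho to both hydroxyls, and aqueous work-up hydrolyses the α-chloro ether to the aldehyde; the minor 5-formyl isomer is expected to be removed by crystallisation.

Step 2
Reactants: 3 methyl 3-formyl-2,4-dihydroxy-6-methylbenzoate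
Product: 4 methyl 3-formyl-2-hydroxy-6-methyl-4-(prop-2-en-1-yloxy)benzoate
Conditions: allyl bromide (1.05 equiv), K2CO3 (1.1 equiv), acetone, 20 °C
Reagents that add atoms: allyl bromide (C=CCBr)
Why: Williamson etherification; O4 is the less hindered phenoxide, O2 being buried between the ester and formyl groups and chelated to the ester carbonyl, so one equivalent of halide should alkylate O4 only.

Step 3
Reactants: 4 methyl 3-formyl-2-hydroxy-6-methyl-4-(prop-2-en-1-yloxy)benzoate
Product: 5 3-formyl-2-hydroxy-6-methyl-4-(prop-2-en-1-yloxy)benzoic acid
Conditions: KOH, DMSO–H2O (4:1), 60 °C; then aq. HCl, 0 °C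
Reagents that add atoms: potassium hydroxide ([K+].[OH-])
Why: Saponification of a hindered ortho-hydroxybenzoate by poorly solvated hydroxide in aqueous DMSO; the water content should keep the medium too weakly basic for allyl-to-propenyl isomerisation, and the ortho-phenoxide aldehyde resists Cannizzaro reaction.

Step 4
Reactants: 3 methyl 3-formyl-2,4-dihydroxy-6-methylbenzoate
Product: 7 methyl 2,4-diacetoxy-3-(acetoxymethyl)-6-methylbenzoate, via benzylic alcohol 6 (not isolated)
Conditions: NaBH4, THF–EtOH, 0 °C; AcOH quench, evaporate; then Ac2O, pyridine, DMAP (cat.), 0 → 20 °C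
Reagents that add atoms: acetic anhydride (CC(=O)OC(C)=O)
Why: Borohydride reduction of the aldehyde followed by exhaustive O-acetylation; capping the 2,6-dihydroxybenzyl alcohol at once blocks ortho-quinone methide formation and deactivates the ring for the radical step.

Step 5
Reactants: 7 methyl 2,4-diacetoxy-3-(acetoxymethyl)-6-methylbenzoate
Product: 8 methyl 2,4-diacetoxy-3-(acetoxymethyl)-6-(dibromomethyl)benzoate
Conditions: NBS (2.3 equiv), AIBN (cat.), PhCF3, 85 °C, visible light
Reagents that add atoms: N-bromosuccinimide (O=C1CCC(=O)N1Br)
Why: Wohl–Ziegler bromination; the single methyl group should be dibrominated as ortho-toluates are, the acylated ring resists electrophilic bromine, and the acetoxymethyl hydrogens, held between two ortho acetoxy groups and bearing an acyloxy substituent, should be abstracted more slowly.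

Step 6
Reactants: 8 methyl 2,4-diacetoxy-3-(acetoxymethyl)-6-(dibromomethyl)benzoate
Product: 11 rac-3,5,7-trihydroxy-6-(hydroxymethyl)-2-benzofuran-1(3H)-one, via formyl triacetate 9 (not isolated), via open formyl acid 10 (not isolated)
Conditions: AgNO3, acetone–H2O, 20 °C, dark; filter; then LiOH, THF–H2O (no alcohol), argon, 0 → 20 °C; then aq. HCl to pH 2, 0 °C
Reagents that add atoms: water (O); lithium hydroxide ([Li+].[OH-])
Why: Silver-assisted hydrolysis of the geminal dibromide gives the aldehyde, saponification removes the three acetates and the methyl ester (the latter helped by the neighbouring formyl hydrate), and on acidification the 2-formylbenzoic acid closes to the racemic 3-hydroxyphthalide by ring–chain tautomerism.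

Step 7
Reactants: 11 rac-3,5,7-trihydroxy-6-(hydroxymethyl)-2-benzofuran-1(3H)-one
Product: 12 prop-2-en-1-yl 6-formyl-2,4-dihydroxy-3-(hydroxymethyl)benzoate
Conditions: allyl bromide (1.1 equiv), KHCO3 (1.1 equiv), DMF, 20 °C
Reagents that add atoms: allyl bromide (C=CCBr)
Why: Carboxylate O-alkylation; hydrogen carbonate deprotonates only the pseudo-acid, whose ring-opened carboxylate is alkylated to the normal allyl ester and so releases the free aldehyde, while the less acidic phenols and the alcohol stay untouched.

Step 8
Reactants: 13 maleic anhydride; 14 allyl alcohol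
Product: 16 (2E)-4-oxo-4-(prop-2-en-1-yloxy)but-2-enoic acid (monoallyl fumarate), via monoallyl maleate 15 (not isolated)
Conditions: toluene, 60 °C; then AlCl3 (3 mol %), 75 °C
Reagents that add atoms: none
Why: Alcoholysis of the cyclic anhydride gives the Z half-ester, and Lewis acid catalysed Z-to-E isomerisation converts it into the thermodynamically favoured fumarate half-ester.

Step 9
Reactants: 12 prop-2-en-1-yl 6-formyl-2,4-dihydroxy-3-(hydroxymethyl)benzoate; 16 monoallyl fumarate
Product: 17 prop-2-en-1-yl 6-formyl-2,4-dihydroxy-3-({[(2E)-4-oxo-4-(prop-2-en-1-yloxy)but-2-enoyl]oxy}methyl)benzoate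
Conditions: PPh3, DIAD (added last), THF, 0 °C
Reagents that add atoms: none
Why: Mitsunobu esterification; the carboxylic acid is by far the most acidic pronucleophile, so the activated primary benzylic alcohol should be esterified while both phenols and the aldehyde are left alone and the E alkene is untouched.

Step 10
Reactants: 5 3-formyl-2-hydroxy-6-methyl-4-(prop-2-en-1-yloxy)benzoic acid; 17 ring B phenol
Product: 18 depside: prop-2-en-1-yl 6-formyl-2-hydroxy-4-{[3-formyl-2-hydroxy-6-methyl-4-(prop-2-en-1-yloxy)benzoyl]oxy}-3-({[(2E)-4-oxo-4-(prop-2-en-1-yloxy)but-2-enoyl]oxy}methyl)benzoate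
Conditions: DCC, DMAP (5 mol %), CH2Cl2, 0 → 20 °C
Reagents that add atoms: none
Why: Steglich esterification; the 4-hydroxyl of 17 (the C1′ oxygen) is the only phenol not chelated to an ortho carbonyl, the 2-hydroxyls of both partners being tied up in hydrogen bonds, so a single aryl ester should form.

Step 11
Reactants: 18 depside
Product: 19 depsidone: prop-2-en-1-yl 4,6-diformyl-8-hydroxy-1-methyl-11-oxo-3-(prop-2-en-1-yloxy)-9-({[(2E)-4-oxo-4-(prop-2-en-1-yloxy)but-2-enoyl]oxy}methyl)-11H-dibenzo[b,e][1,4]dioxepine-7-carboxylate
Conditions: PhI(OCOCF3)2 (1.1 equiv), (CF3)2CHOH, 0.005 M, 0 → 20 °C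
Reagents that add atoms: none
Why: The C3′ phenol of ring B exchanges a trifluoroacetate on trivalent iodine; loss of iodobenzene in the ionising, non-nucleophilic solvent makes ring B a phenoxenium-type electrophile, the ring A C2 hydroxyl adds to its para carbon C6′, and the cyclohexadienone so formed loses the C6′ proton to restore the arene. The closest known reactions are the hypervalent iodine para-functionalisation of phenols by oxygen nucleophiles and the oxidative phenol coupling of depsides to depsidones. The seven-membered ring closes by O-attack on a trigonal carbon with the C1′–C6′ bond inside the new ring (7-endo), the planar aryl ester holding the hydroxyl over C6′. No stereocentre is formed. Regioselectivity follows from the tether, which reaches only C2′ and C6′, and from C2′ being fully substituted, so that only attack at C6′ can end in an arene; chemoselectivity follows from the fact that an iodine-bound ring A phenol has no internal nucleophile within reach of its para carbon C5 and should simply exchange back, while high dilution and 1.1 equiv of oxidant should hold back intermolecular coupling and a second oxidation of the aryloxyphenol product.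

Step 12
Reactants: 19 depsidone
Product: 21 racemic lactol (target constitution with both configurations at the hemiacetal carbon), via open formyl triacid 20 (not isolated)
Conditions: Pd(PPh3)4 (5 mol %), PhNHMe (10 equiv), THF, 20 °C, argon; then cold 0.5 M HCl, precipitation
Reagents that add atoms: none
Why: Tsuji–Trost deallylation; zerovalent palladium ionises the two allyl esters and the allyl aryl ether, the weakly basic aniline traps the allyl units without touching aldehydes, fumarate or lactone, and the freed 2-formylbenzoic acid should close spontaneously to the lactol as both enantiomers.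

Step 13
Reactants: 21 racemic lactol; 22 quinidine or quinine
Product: 23 alkaloid salt of the (R)-lactol (fumaric carboxylate, protonated quinuclidine nitrogen)
Conditions: quinidine or quinine (1.0 equiv; one alkaloid, chosen for the lactol configuration of 23), acetone–MeCN (no alcohol), 45 → 20 °C, slurry ageing; filter
Reagents that add atoms: none
Why: Proposed new method: crystallisation-induced asymmetric transformation of a diastereomeric salt at a racemising lactol carbon, in which the fumaric half-acid forms the alkaloid salt, the two lactol epimers interconvert in solution through the open formyl acid (ring–chain tautomerism helped by the carboxylate–ammonium pair), and the less soluble salt, required to hold the (R)-lactol, is drained from the equilibrium by crystallisation so that the whole batch should converge on it; the closest known processes are the crystallisation of single anomers of mutarotating sugars, salt-driven asymmetric transformations of racemising acids, and dynamic kinetic resolution of 3-hydroxyphthalides by acylation.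

Step 14
Reactants: 23 alkaloid salt of the (R)-lactol
Product: 24 target, (R)-lactol free acid
Conditions: EtOAc–THF / cold 0.5 M HCl, 0 °C, immediate phase separation; Na2SO4; concentrate below 5 °C; heptane
Reagents that add atoms: none
Why: Salt break by acid–base extraction; the alkaloid leaves in water as its hydrochloride and the free acid is precipitated at once from a cold, base-free aprotic phase, in which ring opening of the lactol, which needs acid–base catalysis, should be too slow to erode the (R) configuration.

**Compound list**

1 | methyl orsellinate (methyl 2,4-dihydroxy-6-methylbenzoate) | COC(=O)c1c(C)cc(O)cc1O | starting material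
2 | methyl 3-[chloro(methoxy)methyl]-2,4-dihydroxy-6-methylbenzoate (not isolated) | COC(=O)c1c(C)cc(O)c(C(Cl)OC)c1O | intermediate
3 | methyl 3-formyl-2,4-dihydroxy-6-methylbenzoate | COC(=O)c1c(C)cc(O)c(C=O)c1O | intermediate
4 | methyl 3-formyl-2-hydroxy-6-methyl-4-(prop-2-en-1-yloxy)benzoate | COC(=O)c1c(C)cc(OCC=C)c(C=O)c1O | intermediate
5 | 3-formyl-2-hydroxy-6-methyl-4-(prop-2-en-1-yloxy)benzoic acid | OC(=O)c1c(C)cc(OCC=C)c(C=O)c1O | intermediate
6 | methyl 2,4-dihydroxy-3-(hydroxymethyl)-6-methylbenzoate (not isolated) | COC(=O)c1c(C)cc(O)c(CO)c1O | intermediate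
7 | methyl 2,4-diacetoxy-3-(acetoxymethyl)-6-methylbenzoate | COC(=O)c1c(C)cc(OC(C)=O)c(COC(C)=O)c1OC(C)=O | intermediate
8 | methyl 2,4-diacetoxy-3-(acetoxymethyl)-6-(dibromomethyl)benzoate | COC(=O)c1c(C(Br)Br)cc(OC(C)=O)c(COC(C)=O)c1OC(C)=O | intermediate
9 | methyl 2,4-diacetoxy-3-(acetoxymethyl)-6-formylbenzoate (not isolated) | COC(=O)c1c(C=O)cc(OC(C)=O)c(COC(C)=O)c1OC(C)=O | intermediate
10 | 6-formyl-2,4-dihydroxy-3-(hydroxymethyl)benzoic acid (not isolated) | OC(=O)c1c(C=O)cc(O)c(CO)c1O | intermediate
11 | rac-3,5,7-trihydroxy-6-(hydroxymethyl)-2-benzofuran-1(3H)-one | O=C1OC(O)c2cc(O)c(CO)c(O)c12 | intermediate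
12 | prop-2-en-1-yl 6-formyl-2,4-dihydroxy-3-(hydroxymethyl)benzoate | C=CCOC(=O)c1c(C=O)cc(O)c(CO)c1O | intermediate
13 | maleic anhydride | O=C1OC(=O)C=C1 | starting material
14 | allyl alcohol | C=CCO | starting material
15 | (2Z)-4-oxo-4-(prop-2-en-1-yloxy)but-2-enoic acid, monoallyl maleate (not isolated) | C=CCOC(=O)/C=C\C(=O)O | intermediate
16 | (2E)-4-oxo-4-(prop-2-en-1-yloxy)but-2-enoic acid, monoallyl fumarate | C=CCOC(=O)/C=C/C(=O)O | intermediate
17 | prop-2-en-1-yl 6-formyl-2,4-dihydroxy-3-({[(2E)-4-oxo-4-(prop-2-en-1-yloxy)but-2-enoyl]oxy}methyl)benzoate | C=CCOC(=O)/C=C/C(=O)OCc1c(O)cc(C=O)c(C(=O)OCC=C)c1O | intermediate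
18 | allyl-protected depside (4-O-aroyl ester of 17 with acid 5) | Cc1cc(OCC=C)c(C=O)c(O)c1C(=O)Oc1c(COC(=O)/C=C/C(=O)OCC=C)c(O)c(C(=O)OCC=C)c(C=O)c1 | intermediate
19 | allyl-protected depsidone (11-oxo-11H-dibenzo[b,e][1,4]dioxepine: 1-methyl, 3-allyloxy, 4-formyl, 6-formyl, 7-allyl ester, 8-hydroxy, 9-CH2O allyl fumarate) | Cc1cc(OCC=C)c(C=O)c2c1C(=O)Oc1c(COC(=O)/C=C/C(=O)OCC=C)c(O)c(C(=O)OCC=C)c(C=O)c1O2 | intermediate
20 | 9-({[(2E)-3-carboxyprop-2-enoyl]oxy}methyl)-4,6-diformyl-3,8-dihydroxy-1-methyl-11-oxo-11H-dibenzo[b,e][1,4]dioxepine-7-carboxylic acid (not isolated) | Cc1cc(O)c(C=O)c2c1C(=O)Oc1c(COC(=O)/C=C/C(=O)O)c(O)c(C(=O)O)c(C=O)c1O2 | intermediate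
21 | racemic lactol (3-hydroxyphthalide from the C4′ carboxyl and C5′ formyl of 20) | Cc1cc(O)c(C=O)c2c1C(=O)Oc1c(COC(=O)/C=C/C(=O)O)c(O)c3c(c1O2)C(O)OC3=O | intermediate
22 | quinidine or quinine (the SMILES of 22 and 23 omit the stereocentres of the alkaloid) | C=CC1CN2CCC1CC2C(c1ccnc2ccc(OC)cc12)O | starting material
23 | alkaloid salt of the (R)-lactol | Cc1cc(O)c(C=O)c2c1C(=O)Oc1c(COC(=O)/C=C/C(=O)[O-])c(O)c3c(c1O2)[C@H](O)OC3=O.C=CC1C[NH+]2CCC1CC2C(c1ccnc2ccc(OC)cc12)O | intermediate
24 | CNP0379578.1, (R)-lactol free acid | Cc1cc(O)c(C=O)c2c1C(=O)Oc1c(COC(=O)/C=C/C(=O)O)c(O)c3c(c1O2)[C@H](O)OC3=O | target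

**Count.** Total steps: 14. Longest linear sequence: 11 steps (1, 4, 5, 6, 7, 9, 10, 11, 12, 13, 14).

**Steps most likely to fail**

1. Step 13 (crystallisation-induced asymmetric transformation). The two diastereomeric salts may co-crystallise, or epimerisation in the slurry may be too slow to feed the crystal. Fallback, from 21 back to 24: the racemising lactol is resolved by preparative chromatography on an immobilised polysaccharide chiral stationary phase (acidified heptane–ethyl acetate, column and fractions kept near −20 °C); the (R) fraction is precipitated cold, and the (S) fraction is left to re-equilibrate in solution at room temperature and re-injected. This fallback makes no new compound (F0).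

2. Step 11 (oxidative ether closure). Ligand exchange and ionisation on the electron-poor ring B may stall, the aryloxyphenol product may be oxidised a second time, or oxidation may be diverted to ring A with capture by solvent. Fallback, from 17 back to 19: electrophilic bromination of the only ring C–H (NBS, MeCN, 0 °C) should give prop-2-en-1-yl 5-bromo-6-formyl-2,4-dihydroxy-3-({[(2E)-4-oxo-4-(prop-2-en-1-yloxy)but-2-enoyl]oxy}methyl)benzoate F1. Steglich esterification of F1 with acid 5 under the conditions of step 10 should give the 6′-bromo depside F2. A copper-catalysed intramolecular Ullmann O-arylation (CuI, N,N-dimethylglycine, K3PO4, dioxane, 90 °C) of the ring A C2 hydroxyl on the C6′ bromide then forms the same ether bond and delivers 19.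

3. Step 5 (dibromination). Hydrogen abstraction at the acetoxymethyl group may compete, or the reaction may stall at the monobromide, giving mixtures. Fallback, from 7 back to 9: one equivalent of NBS under the same radical conditions should give methyl 2,4-diacetoxy-3-(acetoxymethyl)-6-(bromomethyl)benzoate F3, which is oxidised with N-methylmorpholine N-oxide in MeCN (amine oxide oxidation of a benzylic bromide) to aldehyde 9; the route resumes with the LiOH stage of step 6.

**Further compounds**

F0 | step 13 | none | none
F1 | step 11 | prop-2-en-1-yl 5-bromo-6-formyl-2,4-dihydroxy-3-({[(2E)-4-oxo-4-(prop-2-en-1-yloxy)but-2-enoyl]oxy}methyl)benzoate | C=CCOC(=O)/C=C/C(=O)OCc1c(O)c(Br)c(C=O)c(C(=O)OCC=C)c1O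
F2 | step 11 | 6′-bromo depside (depside 18 with Br on C6′) | Cc1cc(OCC=C)c(C=O)c(O)c1C(=O)Oc1c(COC(=O)/C=C/C(=O)OCC=C)c(O)c(C(=O)OCC=C)c(C=O)c1Br
F3 | step 5 | methyl 2,4-diacetoxy-3-(acetoxymethyl)-6-(bromomethyl)benzoate | COC(=O)c1c(CBr)cc(OC(C)=O)c(COC(C)=O)c1OC(C)=O
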